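**Strategy.** Ring A of the target (eremophilane numbering; C1–C4 plus C5 and C10) is a cyclohexanone whose C1–C2(=O)–C3–C4(CH3) unit is a masked 2-silyloxy-1,3-pentadiene. Everything rests on cutting C1–C10 and C4–C5: an intermolecular Diels–Alder reaction joins (E)-2-(triisopropylsilyloxy)penta-1,3-diene to the C5=C10 double bond of a shikimate-derived 3-formylcyclohex-2-enone that already carries the C7 isopropenyl group and the C8 tiglate. One operation builds ring A, the cis ring fusion and three stereocentres (C4, C5, C10). The formyl group activates, directs regiochemistry and endo selectivity, and later becomes the angular methyl; the C9 ketone is reduced to the axial alcohol.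

Key step: step 10

Convention: eremophilane numbering is used for bicyclic compounds (ring A = C1–C5, C10; ring B = C5–C10; C14 = carbon on C5; C15 = methyl on C4; isopropenyl on C7). β is the face of the C4 and C5 methyl groups. Monocyclic intermediates keep shikimate numbering.

Assumption: the C4 hydroxyl of methyl shikimate, flanked by two oxygenated carbons, is taken to be the slowest to silylate, so that 3,5-bis-silylation is selective.

**Step 1**
Reactants: 1 (−)-shikimic acid
Product: 2 methyl shikimate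
Conditions: MeOH, camphorsulfonic acid (cat.), reflux
Reagents that add atoms: methanol, CO
Why: Fischer esterification of the conjugated acid leaves the three stereocentres untouched.

**Step 2**
Reactants: 2 methyl shikimate
Product: 3 methyl 3,5-bis-O-(tert-butyldimethylsilyl)shikimate
Conditions: t-BuMe2SiCl (2.2 equiv), imidazole, DMF, 0 °C to rt
Reagents that add atoms: tert-butyldimethylsilyl chloride, CC(C)(C)[Si](C)(C)Cl
Why: Regioselective silylation should leave only the most hindered, doubly flanked C4 hydroxyl free.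

**Step 3**
Reactants: 3 methyl 3,5-bis-O-(tert-butyldimethylsilyl)shikimate
Product: 4 methyl 3,5-bis-O-(tert-butyldimethylsilyl)-4-O-methanesulfonylshikimate
Conditions: MsCl, Et3N, CH2Cl2, 0 °C
Reagents that add atoms: methanesulfonyl chloride, CS(=O)(=O)Cl
Why: Sulfonylation through the small sulfene intermediate should activate the hindered C4 hydroxyl with retention.

**Step 4**
Reactants: 4 methyl 3,5-bis-O-(tert-butyldimethylsilyl)-4-O-methanesulfonylshikimate
Product: 6 methyl (3R,4S,5R)-4,5-epoxy-3-hydroxycyclohex-1-ene-1-carboxylate (epoxide trans to the 3-hydroxyl), via methyl 4-O-mesylshikimate 5 (not isolated)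
Conditions: n-Bu4NF (3 equiv), THF, 0 °C to rt
Reagents that add atoms: none
Why: Fluoride desilylation frees the C5 alkoxide, which is anti to the mesylate and closes the epoxide by intramolecular Williamson SN2 with inversion at C4; the cis C3 alkoxide cannot displace it.

**Step 5**
Reactants: 6 methyl (3R,4S,5R)-4,5-epoxy-3-hydroxycyclohex-1-ene-1-carboxylate
Product: 7 methyl (3R,4R,5R)-3,4-dihydroxy-5-(prop-1-en-2-yl)cyclohex-1-ene-1-carboxylate
Conditions: CH2=C(CH3)MgBr (3.5 equiv), CuI (10 mol%), THF, −30 °C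
Reagents that add atoms: isopropenylmagnesium bromide, C=C(C)[Mg]Br
Why: Copper-catalysed Grignard opening of the epoxide should occur trans-diaxially (Fürst–Plattner) at C5, the carbon remote from the C3 oxygen, with inversion, so the isopropenyl group ends trans to the new C4 hydroxyl.

**Step 6**
Reactants: 7 methyl (3R,4R,5R)-3,4-dihydroxy-5-(prop-1-en-2-yl)cyclohex-1-ene-1-carboxylate
Product: 8 (1R,2R,6R)-4-(hydroxymethyl)-6-(prop-1-en-2-yl)cyclohex-3-ene-1,2-diol
Conditions: i-Bu2AlH (5 equiv), CH2Cl2, −78 to 0 °C; aq. potassium sodium tartrate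
Reagents that add atoms: none
Why: Hydride reduction of the conjugated ester gives the primary allylic alcohol without touching the alkenes.

**Step 7**
Reactants: 8 (1R,2R,6R)-4-(hydroxymethyl)-6-(prop-1-en-2-yl)cyclohex-3-ene-1,2-diol
Product: 9 (4R,5R)-4-hydroxy-3-oxo-5-(prop-1-en-2-yl)cyclohex-1-ene-1-carbaldehyde
Conditions: MnO2 (activated, excess), CH2Cl2, rt
Reagents that add atoms: none
Why: Allylic oxidation with MnO2 should convert both allylic alcohols (primary to formyl, secondary to ketone) and spare the non-allylic hydroxyl.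

**Step 8**
Reactants: 9 (4R,5R)-4-hydroxy-3-oxo-5-(prop-1-en-2-yl)cyclohex-1-ene-1-carbaldehyde
Product: 10 (1R,6R)-4-formyl-2-oxo-6-(prop-1-en-2-yl)cyclohex-3-en-1-yl (2E)-2-methylbut-2-enoate
Conditions: tigloyl chloride, pyridine, DMAP (cat.), CH2Cl2, 0 °C
Reagents that add atoms: (E)-2-methylbut-2-enoyl chloride (tigloyl chloride), C/C=C(\C)C(=O)Cl
Why: Nucleophile-catalysed acylation of the only hydroxyl installs the final C8 tiglate, which stays equatorial and trans to the isopropenyl group.

**Step 9**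
Reactants: 11 (E)-pent-3-en-2-one
Product: 13 (E)-triisopropyl(penta-1,3-dien-2-yloxy)silane, via lithium (E)-penta-1,3-dien-2-olate 12 (not isolated)
Conditions: LiN(i-Pr)2, THF, −78 °C; then i-Pr3SiOTf, −78 to 0 °C
Reagents that add atoms: triisopropylsilyl trifluoromethanesulfonate, CC(C)[Si](C(C)C)(C(C)C)OS(=O)(=O)C(F)(F)F
Why: Kinetic deprotonation at the methyl ketone carbon and O-silylation give the cross-conjugated 2-silyloxydiene with the (E)-alkene intact.

**Step 10**
Reactants: 10 (1R,6R)-4-formyl-2-oxo-6-(prop-1-en-2-yl)cyclohex-3-en-1-yl (2E)-2-methylbut-2-enoate, 13 (E)-triisopropyl(penta-1,3-dien-2-yloxy)silane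
Product: 14 8α-tigloyloxy-9-oxo-2-(triisopropylsilyloxy)-10βH-eremophila-2,11-dien-14-al (cis-fused; 4β-methyl, 5β-formyl, 7β-isopropenyl)
Conditions: 13 (2.5 equiv), toluene, BHT (cat.), 80 °C, sealed tube
Reagents that add atoms: none
Why: Thermal normal-demand Diels–Alder reaction of a 2-silyloxydiene with a 3-formylcyclohex-2-enone (closest known type: silyloxydiene additions to carvone-type cyclohexenones and to cycloalkenecarbaldehydes), concerted but asynchronous, with the nucleophilic CH2 terminus (C1) bonding first to C10, the less substituted carbon β to the more electrophilic formyl group, and C4 closing onto C5. Ring A is closed in the intermolecular suprafacial [4+2] mode, so the C5 formyl group and H10 must come out cis (cis-decalin). The face is set by C7: the diene should add axially to the half-chair enone anti to the pseudo-equatorial isopropenyl group, as in carvone cycloadditions, which places both new bonds on the α-face. The C4 methyl is set by the Alder endo rule: with the (E)-diene and the formyl group endo, the methyl ends cis to the formyl carbon; the ring-endo alternative is disfavoured because the C2 OSi(i-Pr)3 group would sit over ring B. The step needs formyl-directed over ketone-directed regiochemistry and formyl-endo over ring-endo orientation; both are secured by the higher electrophilicity and lower substitution of C10 compared with the fully substituted C5, and the silyl enol ether that results fixes the future ketone at C2.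

**Step 11**
Reactants: 14 8α-tigloyloxy-9-oxo-2-(triisopropylsilyloxy)-10βH-eremophila-2,11-dien-14-al
Product: 15 14-(p-toluenesulfonyl)hydrazone of 14
Conditions: TsNHNH2 (1.05 equiv), THF, rt
Reagents that add atoms: p-toluenesulfonyl hydrazide, Cc1ccc(cc1)S(=O)(=O)NN
Why: Hydrazone condensation should be chemoselective for the aldehyde over the hindered, doubly flanked C9 ketone.

**Step 12**
Reactants: 15 14-(p-toluenesulfonyl)hydrazone of 14
Product: 16 9α-hydroxy-8α-tigloyloxy-2-(triisopropylsilyloxy)-10βH-eremophila-2,11-dien-14-al 14-(p-toluenesulfonyl)hydrazone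
Conditions: LiBH(s-Bu)3 (2.5 equiv), THF, −78 °C; AcOH quench at −78 °C
Reagents that add atoms: none
Why: Bulky-hydride ketone reduction should deliver hydride along the equatorial trajectory from the β-face, because axial attack is blocked by the syn-axial C4 carbon on C5, giving the axial 9α-alcohol cis to the C8 ester; the cold acidic quench avoids acyl migration.

**Step 13**
Reactants: 16 9α-hydroxy-8α-tigloyloxy-2-(triisopropylsilyloxy)-10βH-eremophila-2,11-dien-14-al 14-(p-toluenesulfonyl)hydrazone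
Product: 19 8α-tigloyloxy-2-(triisopropylsilyloxy)-10βH-eremophila-2,11-dien-9α-ol, via N-alkyl-N'-tosylhydrazine 17 (not isolated), via alkyldiazene 18 (not isolated)
Conditions: catecholborane (3 equiv), CHCl3, 0 °C to rt; then NaOAc·3H2O, 60 °C
Reagents that add atoms: none
Why: Reductive deoxygenation of the tosylhydrazone (hydride addition to C=N, loss of sulfinate, then loss of N2 from the diazene) turns the formyl carbon into the angular methyl without touching esters, alkenes or the silyl enol ether.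

**Step 14**
Reactants: 19 8α-tigloyloxy-2-(triisopropylsilyloxy)-10βH-eremophila-2,11-dien-9α-ol
Product: 20 9α-senecioyloxy-8α-tigloyloxy-2-(triisopropylsilyloxy)-10βH-eremophila-2,11-diene
Conditions: 3-methylbut-2-enoyl chloride, pyridine, DMAP, CH2Cl2, 0 °C to rt
Reagents that add atoms: 3-methylbut-2-enoyl chloride (senecioyl chloride), CC(C)=CC(=O)Cl
Why: DMAP-catalysed acylation of the single free, axial hydroxyl installs the senecioate with retention at C9.

**Step 15**
Reactants: 20 9α-senecioyloxy-8α-tigloyloxy-2-(triisopropylsilyloxy)-10βH-eremophila-2,11-diene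
Product: 21 8α-tigloyloxy-9α-senecioyloxy-10βH-eremophil-11-en-2-one (4S,5R,7R,8R,9S,10S), CNP0181050.1
Conditions: HF·pyridine, THF, 0 °C
Reagents that add atoms: none
Why: Fluoride-assisted protodesilylation of the silyl enol ether releases the C2 ketone; C3 becomes a CH2 group, so no stereocentre is affected.

**Compound list**
1 | (−)-shikimic acid | O=C(O)C1=C[C@@H](O)[C@@H](O)[C@H](O)C1 | starting material
2 | methyl shikimate | COC(=O)C1=C[C@@H](O)[C@@H](O)[C@H](O)C1 | intermediate
3 | methyl 3,5-bis-O-(tert-butyldimethylsilyl)shikimate | COC(=O)C1=C[C@@H](O[Si](C)(C)C(C)(C)C)[C@@H](O)[C@H](O[Si](C)(C)C(C)(C)C)C1 | intermediate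
4 | methyl 3,5-bis-O-(tert-butyldimethylsilyl)-4-O-methanesulfonylshikimate | COC(=O)C1=C[C@@H](O[Si](C)(C)C(C)(C)C)[C@@H](OS(C)(=O)=O)[C@H](O[Si](C)(C)C(C)(C)C)C1 | intermediate
5 | methyl 4-O-mesylshikimate | COC(=O)C1=C[C@@H](O)[C@@H](OS(C)(=O)=O)[C@H](O)C1 | intermediate
6 | methyl (3R,4S,5R)-4,5-epoxy-3-hydroxycyclohex-1-ene-1-carboxylate | COC(=O)C1=C[C@@H](O)[C@@H]2O[C@@H]2C1 | intermediate
7 | methyl (3R,4R,5R)-3,4-dihydroxy-5-(prop-1-en-2-yl)cyclohex-1-ene-1-carboxylate | COC(=O)C1=C[C@@H](O)[C@H](O)[C@@H](C(C)=C)C1 | intermediate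
8 | (1R,2R,6R)-4-(hydroxymethyl)-6-(prop-1-en-2-yl)cyclohex-3-ene-1,2-diol | OCC1=C[C@@H](O)[C@H](O)[C@@H](C(C)=C)C1 | intermediate
9 | (4R,5R)-4-hydroxy-3-oxo-5-(prop-1-en-2-yl)cyclohex-1-ene-1-carbaldehyde | O=CC1=CC(=O)[C@H](O)[C@@H](C(C)=C)C1 | intermediate
10 | (1R,6R)-4-formyl-2-oxo-6-(prop-1-en-2-yl)cyclohex-3-en-1-yl (2E)-2-methylbut-2-enoate | O=CC1=CC(=O)[C@H](OC(=O)/C(C)=C/C)[C@@H](C(C)=C)C1 | intermediate
11 | (E)-pent-3-en-2-one | C/C=C/C(C)=O | starting material
12 | lithium (E)-penta-1,3-dien-2-olate | [Li+].C=C([O-])/C=C/C | intermediate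
13 | (E)-triisopropyl(penta-1,3-dien-2-yloxy)silane | C=C(O[Si](C(C)C)(C(C)C)C(C)C)/C=C/C | intermediate
14 | 8α-tigloyloxy-9-oxo-2-(triisopropylsilyloxy)-10βH-eremophila-2,11-dien-14-al | C=C(C)[C@H]1C[C@@]2(C=O)[C@H](CC(O[Si](C(C)C)(C(C)C)C(C)C)=C[C@@H]2C)C(=O)[C@@H]1OC(=O)/C(C)=C/C | intermediate
15 | 14-(p-toluenesulfonyl)hydrazone of 14 | C=C(C)[C@H]1C[C@@]2(/C=N/NS(=O)(=O)c3ccc(C)cc3)[C@H](CC(O[Si](C(C)C)(C(C)C)C(C)C)=C[C@@H]2C)C(=O)[C@@H]1OC(=O)/C(C)=C/C | intermediate
16 | 9α-hydroxy analogue of 15 | C=C(C)[C@H]1C[C@@]2(/C=N/NS(=O)(=O)c3ccc(C)cc3)[C@H](CC(O[Si](C(C)C)(C(C)C)C(C)C)=C[C@@H]2C)[C@H](O)[C@@H]1OC(=O)/C(C)=C/C | intermediate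
17 | N-alkyl-N'-tosylhydrazine (C14–N single bond) | C=C(C)[C@H]1C[C@@]2(CNNS(=O)(=O)c3ccc(C)cc3)[C@H](CC(O[Si](C(C)C)(C(C)C)C(C)C)=C[C@@H]2C)[C@H](O)[C@@H]1OC(=O)/C(C)=C/C | intermediate
18 | alkyldiazene (C14–N=NH) | C=C(C)[C@H]1C[C@@]2(CN=N)[C@H](CC(O[Si](C(C)C)(C(C)C)C(C)C)=C[C@@H]2C)[C@H](O)[C@@H]1OC(=O)/C(C)=C/C | intermediate
19 | 8α-tigloyloxy-2-(triisopropylsilyloxy)-10βH-eremophila-2,11-dien-9α-ol | C=C(C)[C@H]1C[C@@]2(C)[C@H](CC(O[Si](C(C)C)(C(C)C)C(C)C)=C[C@@H]2C)[C@H](O)[C@@H]1OC(=O)/C(C)=C/C | intermediate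
20 | 9α-senecioyloxy-8α-tigloyloxy-2-(triisopropylsilyloxy)-10βH-eremophila-2,11-diene | C=C(C)[C@H]1C[C@@]2(C)[C@H](CC(O[Si](C(C)C)(C(C)C)C(C)C)=C[C@@H]2C)[C@H](OC(=O)C=C(C)C)[C@@H]1OC(=O)/C(C)=C/C | intermediate
21 | 8α-tigloyloxy-9α-senecioyloxy-10βH-eremophil-11-en-2-one (CNP0181050.1) | C=C(C)[C@H]1C[C@@]2(C)[C@H](CC(=O)C[C@@H]2C)[C@H](OC(=O)C=C(C)C)[C@@H]1OC(=O)/C(C)=C/C | target

**Step count.** Total: 15 steps. Longest linear sequence: 14 steps (steps 1–8 and 10–15; step 9 is a one-step branch).

**Steps most likely to fail**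

Step 10 (key cycloaddition). The diene may follow the ring ketone instead of the formyl group (reversed regiochemistry), may add with ring B endo (wrong C4 configuration), or may show poor facial discrimination. The fallback keeps C9 at the alcohol level during the cycloaddition, so that the formyl group is the only acceptor and an allylic silyloxy group reinforces the facial bias. It sets out from triol 8. The primary allylic alcohol alone is oxidised (TEMPO cat., PhI(OAc)2, CH2Cl2) to (3R,4R,5R)-3,4-dihydroxy-5-(prop-1-en-2-yl)cyclohex-1-ene-1-carbaldehyde F1. The less hindered allylic hydroxyl is silylated (Et3SiCl, imidazole, CH2Cl2, −40 °C) to the 3-O-triethylsilyl ether F2, and the remaining hydroxyl is tigloylated (tigloyl chloride, pyridine, DMAP) to the enal F3. Diene 13 is added to F3 (toluene, 110 °C, or Me2AlCl, CH2Cl2, −78 °C), anti to both β-substituents, to give the 9β-triethylsilyloxy adduct F4. The secondary silyl ether is cleaved selectively (pyridinium p-toluenesulfonate, MeOH, 0 °C) to the 9β-alcohol F5, and buffered Dess–Martin oxidation (NaHCO3, CH2Cl2) comes back to the route at ketone 14.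

Step 5 (epoxide opening). The organomagnesium reagent may attack the conjugated ester (1,2- or 1,4-addition), or base-induced elimination toward an aromatic ring may compete with opening. The fallback removes the ester first. It sets out from epoxide 6, which is reduced with i-Bu2AlH (CH2Cl2, −78 °C) to [(3R,4S,5R)-4,5-epoxy-3-hydroxycyclohex-1-en-1-yl]methanol F6. The same copper-catalysed isopropenyl Grignard opening on F6, which now has no acceptor, gives triol 8 directly, where the route is rejoined (step 6 is then not needed).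

Step 13 (formyl to methyl). Hydride addition to the hindered, neopentyl-type hydrazone may stall, or the hydrazone may hydrolyse back before reduction. The fallback replaces the hydrazone path by a radical deoxygenation. It sets out from adduct 14, in which LiBH(s-Bu)3 (THF, −78 °C) reduces both carbonyl groups to 8α-tigloyloxy-2-(triisopropylsilyloxy)-10βH-eremophila-2,11-diene-9α,14-diol F7. The primary hydroxyl alone reacts with O-phenyl chlorothionoformate (pyridine, CH2Cl2, 0 °C) to give the 14-O-phenoxythiocarbonyl derivative F8. Barton–McCombie deoxygenation (Bu3SnH, AIBN, toluene, 110 °C) then gives 19, where the route is rejoined.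

**Further compounds**
F1 | step 10 | (3R,4R,5R)-3,4-dihydroxy-5-(prop-1-en-2-yl)cyclohex-1-ene-1-carbaldehyde | O=CC1=C[C@@H](O)[C@H](O)[C@@H](C(C)=C)C1
F2 | step 10 | (3R,4R,5R)-4-hydroxy-5-(prop-1-en-2-yl)-3-(triethylsilyloxy)cyclohex-1-ene-1-carbaldehyde | O=CC1=C[C@@H](O[Si](CC)(CC)CC)[C@H](O)[C@@H](C(C)=C)C1
F3 | step 10 | (1R,2R,6R)-4-formyl-6-(prop-1-en-2-yl)-2-(triethylsilyloxy)cyclohex-3-en-1-yl (2E)-2-methylbut-2-enoate | O=CC1=C[C@@H](O[Si](CC)(CC)CC)[C@H](OC(=O)/C(C)=C/C)[C@@H](C(C)=C)C1
F4 | step 10 | 9β-(triethylsilyloxy)-8α-tigloyloxy-2-(triisopropylsilyloxy)-10βH-eremophila-2,11-dien-14-al | C=C(C)[C@H]1C[C@@]2(C=O)[C@H](CC(O[Si](C(C)C)(C(C)C)C(C)C)=C[C@@H]2C)[C@@H](O[Si](CC)(CC)CC)[C@@H]1OC(=O)/C(C)=C/C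
F5 | step 10 | 9β-hydroxy-8α-tigloyloxy-2-(triisopropylsilyloxy)-10βH-eremophila-2,11-dien-14-al | C=C(C)[C@H]1C[C@@]2(C=O)[C@H](CC(O[Si](C(C)C)(C(C)C)C(C)C)=C[C@@H]2C)[C@@H](O)[C@@H]1OC(=O)/C(C)=C/C
F6 | step 5 | [(3R,4S,5R)-4,5-epoxy-3-hydroxycyclohex-1-en-1-yl]methanol | OCC1=C[C@@H](O)[C@@H]2O[C@@H]2C1
F7 | step 13 | 8α-tigloyloxy-2-(triisopropylsilyloxy)-10βH-eremophila-2,11-diene-9α,14-diol | C=C(C)[C@H]1C[C@@]2(CO)[C@H](CC(O[Si](C(C)C)(C(C)C)C(C)C)=C[C@@H]2C)[C@H](O)[C@@H]1OC(=O)/C(C)=C/C
F8 | step 13 | 14-O-(phenoxythiocarbonyl) derivative of F7 | C=C(C)[C@H]1C[C@@]2(COC(=S)Oc3ccccc3)[C@H](CC(O[Si](C(C)C)(C(C)C)C(C)C)=C[C@@H]2C)[C@H](O)[C@@H]1OC(=O)/C(C)=C/C
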